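**Strategy.** The pentasubstituted acylphloroglucinol ring is not functionalised but built: its C(acyl)–C(OH) bond is formed by a biomimetic Claisen recyclisation of a 4-methoxy-3-prenyl-6-(2-oxoalkyl)-2-pyranone, a lactone-masked tetraketide. The step exploits the 1,3,5-oxygen pattern of the benzene ring with OMe para to the 2-methylbutanoyl group: the pyranone C4–OMe becomes the aryl OMe, C3-prenyl its neighbour, the lactone carbonyl a phenol carbon, and the side-chain ketone the chelated aryl ketone. One operation therefore delivers the arene with every substituent placed and a single free CH, which then takes the methylene-linked 4-hydroxy-2-pyranone. The precursor comes from triacetic acid lactone by C3-prenylation, O-methylation and lateral acylation with an (R)-2-methylbutanoyl donor.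

Key step: step 5

Assumption: the stereocentre of the target is (R), and (R)-2-methylbutanoic acid of high ee is taken as a commercial chiral-pool material. Prenyl means 3-methylbut-2-en-1-yl. Silyl enol ether 12 is used as its E/Z mixture, since both isomers give 15.

**Step 1**
Reactants: 1 4-hydroxy-6-methyl-2H-pyran-2-one (triacetic acid lactone); 2 3-methylbut-2-en-1-yl acetate (prenyl acetate)
Product: 3 4-hydroxy-6-methyl-3-(3-methylbut-2-en-1-yl)-2H-pyran-2-one
Conditions: Pd(PPh3)4 (5 mol %), DBU (1.1 equiv), THF, 60 °C, slow addition of 2 (1.0 equiv)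
Reagents that add atoms: none
Why: Tsuji–Trost allylation, in which the soft C3 carbon of the DBU pyronate attacks the 1,1-dimethyl-π-allylpalladium complex at its unhindered CH2 terminus, while any 4-O-prenyl ether formed kinetically is re-ionised by Pd(0) and funnelled to the C3-prenyl product; no stereocentre is formed.

**Step 2**
Reactants: 3 4-hydroxy-6-methyl-3-(3-methylbut-2-en-1-yl)-2H-pyran-2-one
Product: 4 4-methoxy-6-methyl-3-(3-methylbut-2-en-1-yl)-2H-pyran-2-one
Conditions: Me2SO4 (1.2 equiv), K2CO3, acetone, reflux
Reagents that add atoms: dimethyl sulfate, COS(=O)(=O)OC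
Why: Williamson-type O-methylation of the vinylogous acid (pKa about 5) with a hard methylating agent under carbonate conditions, which for 4-hydroxy-2-pyranones favours the 4-methoxy-2-pyranone over the 2-methoxy-4-pyranone isomer.

**Step 3**
Reactants: 5 (R)-2-methylbutanoic acid
Product: 7 (2R)-N-methoxy-N,2-dimethylbutanamide, via acyl imidazolide 6 (not isolated)
Conditions: CDI, CH2Cl2, 0 °C to rt; then MeNH(OMe)·HCl, rt
Reagents that add atoms: N,O-dimethylhydroxylamine hydrochloride, CNOC.Cl
Why: Weinreb amide formation through the acyl imidazolide; the α-branched acyl group has no activating α-heteroatom and meets only imidazole as base, so the (R) centre should be retained.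

**Step 4**
Reactants: 4 4-methoxy-6-methyl-3-(3-methylbut-2-en-1-yl)-2H-pyran-2-one; 7 (2R)-N-methoxy-N,2-dimethylbutanamide
Product: 8 4-methoxy-6-[(3R)-3-methyl-2-oxopentyl]-3-(3-methylbut-2-en-1-yl)-2H-pyran-2-one
Conditions: LDA (1.1 equiv), THF, −78 °C; then 7, −78 to −20 °C; aq NH4Cl
Reagents that add atoms: none
Why: Lateral (vinylogous) lithiation of the C6 methyl group, the only acidic site once C3 is blocked, followed by Weinreb ketone synthesis, in which the chelated tetrahedral adduct survives until the quench, so that over-addition is prevented and neither the new doubly activated CH2 nor the α-stereocentre meets free base.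

**Step 5**
Reactants: 8 4-methoxy-6-[(3R)-3-methyl-2-oxopentyl]-3-(3-methylbut-2-en-1-yl)-2H-pyran-2-one
Product: 10 (2R)-1-[2,6-dihydroxy-4-methoxy-3-(3-methylbut-2-en-1-yl)phenyl]-2-methylbutan-1-one, via ring-opened triketide ester 9 (not isolated)
Conditions: Mg(OMe)2 (4 equiv), MeOH, reflux; then 1 M HCl, 0 °C
Reagents that add atoms: none
Why: Methoxide opens the lactone at C2 to the (2E)-3-methoxy-5,7-dioxo ester 9, a tetraketide methyl ester whose C3 carbonyl is masked as the methyl enol ether; the magnesium-chelated β-diketonate carbon C6 then attacks the ester carbonyl C1, methoxide is expelled, and enolisation of the cyclohexadienone gives the benzene ring irreversibly. The closest known reaction type is the base-mediated biomimetic Claisen (Dieckmann) recyclisation of 6-(2-oxoalkyl)-4-hydroxy- and 4-methoxy-2-pyranones and of 3,5,7-triketo esters to acylphloroglucinols, the chemical counterpart of the ring closure of type III polyketide synthases. The one ring is closed between C6 and C1 in a 6-(enolexo)-exo-trig mode, which is possible because the double bond inherited from the pyranone holds C1 and C4 cis. No stereocentre is formed, and the existing (R) centre is α′ to a ketone that is held as a magnesium enolate or as the phenoxide-chelated aryl ketone throughout, so its C–H should not be removed by methoxide. The step needs Claisen over aldol closure and a fixed position for the methyl ether: the prenyl group on C2 makes the aldol mode (C2 onto C7) a reversible dead end that cannot aromatise, and the preformed enol ether places OMe para to the acyl group and prenyl between OH and OMe, so no regioisomer can arise.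

**Step 6**
Reactants: 11 pentan-3-one
Product: 12 3-(trimethylsilyloxy)pent-2-ene (E/Z mixture)
Conditions: TMSCl, Et3N, DMF, 80 °C
Reagents that add atoms: chlorotrimethylsilane, C[Si](C)(C)Cl
Why: Thermodynamic silyl enol ether formation from a symmetrical ketone, so only one regioisomer is possible and the E/Z ratio does not matter.

**Step 7**
Reactants: 12 3-(trimethylsilyloxy)pent-2-ene; 13 malonyl dichloride
Product: 15 6-ethyl-4-hydroxy-5-methyl-2H-pyran-2-one, via diketo acid chloride 14 (not isolated)
Conditions: Et2O, −78 °C to rt
Reagents that add atoms: none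
Why: C-Acylation of the silyl enol ether by one acid chloride terminus gives 14, whose enol oxygen closes onto the second acid chloride (6-exo-trig lactonisation), the established 4-hydroxy-2-pyranone synthesis from silyl enol ethers and malonyl dichloride.

**Step 8**
Reactants: 15 6-ethyl-4-hydroxy-5-methyl-2H-pyran-2-one; 10 (2R)-1-[2,6-dihydroxy-4-methoxy-3-(3-methylbut-2-en-1-yl)phenyl]-2-methylbutan-1-one
Product: 18 3-{[2,4-dihydroxy-6-methoxy-3-[(2R)-2-methylbutanoyl]-5-(3-methylbut-2-en-1-yl)phenyl]methyl}-6-ethyl-4-hydroxy-5-methyl-2H-pyran-2-one (target), via pyranone Mannich base 16 (not isolated), via pyranone methide 17 (not isolated)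
Conditions: 15, CH2=NMe2+ I− (1.0 equiv), MeCN, rt; then 10 (1.0 equiv), 50 °C
Reagents that add atoms: Eschenmoser's salt (N,N-dimethylmethyleneiminium iodide), C=[N+](C)C.[I-]
Why: Mannich aminomethylation at the nucleophilic C3 of the pyranone, loss of dimethylamine to the 3-methylidene-pyran-2,4-dione 17 and Friedel–Crafts-type conjugate addition of the only unsubstituted ring carbon of 10 (ortho to OH and OMe), under neutral, mild conditions that should leave the prenyl group and the α-stereocentre untouched.

**Compound list**
1 | 4-hydroxy-6-methyl-2H-pyran-2-one (triacetic acid lactone) | Cc1cc(O)cc(=O)o1 | starting material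
2 | 3-methylbut-2-en-1-yl acetate (prenyl acetate) | CC(=O)OCC=C(C)C | starting material
3 | 4-hydroxy-6-methyl-3-(3-methylbut-2-en-1-yl)-2H-pyran-2-one | Cc1cc(O)c(CC=C(C)C)c(=O)o1 | intermediate
4 | 4-methoxy-6-methyl-3-(3-methylbut-2-en-1-yl)-2H-pyran-2-one | COc1cc(C)oc(=O)c1CC=C(C)C | intermediate
5 | (R)-2-methylbutanoic acid | CC[C@@H](C)C(=O)O | starting material
6 | (2R)-1-(1H-imidazol-1-yl)-2-methylbutan-1-one | CC[C@@H](C)C(=O)n1ccnc1 | intermediate (not isolated)
7 | (2R)-N-methoxy-N,2-dimethylbutanamide | CC[C@@H](C)C(=O)N(C)OC | intermediate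
8 | 4-methoxy-6-[(3R)-3-methyl-2-oxopentyl]-3-(3-methylbut-2-en-1-yl)-2H-pyran-2-one | COc1cc(CC(=O)[C@H](C)CC)oc(=O)c1CC=C(C)C | intermediate
9 | methyl (2E,8R)-3-methoxy-8-methyl-2-(3-methylbut-2-en-1-yl)-5,7-dioxodec-2-enoate | COC(=O)/C(CC=C(C)C)=C(\CC(=O)CC(=O)[C@H](C)CC)OC | intermediate (not isolated)
10 | (2R)-1-[2,6-dihydroxy-4-methoxy-3-(3-methylbut-2-en-1-yl)phenyl]-2-methylbutan-1-one | CC[C@@H](C)C(=O)c1c(O)cc(OC)c(CC=C(C)C)c1O | intermediate
11 | pentan-3-one | CCC(=O)CC | starting material
12 | 3-(trimethylsilyloxy)pent-2-ene (E/Z mixture) | CC=C(CC)O[Si](C)(C)C | intermediate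
13 | malonyl dichloride | O=C(Cl)CC(=O)Cl | starting material
14 | 4-methyl-3,5-dioxoheptanoyl chloride (racemic) | CCC(=O)C(C)C(=O)CC(=O)Cl | intermediate (not isolated)
15 | 6-ethyl-4-hydroxy-5-methyl-2H-pyran-2-one | CCc1oc(=O)cc(O)c1C | intermediate
16 | 3-[(dimethylamino)methyl]-6-ethyl-4-hydroxy-5-methyl-2H-pyran-2-one | CCc1oc(=O)c(CN(C)C)c(O)c1C | intermediate (not isolated)
17 | 6-ethyl-5-methyl-3-methylidene-2H-pyran-2,4(3H)-dione | CCC1=C(C)C(=O)C(=C)C(=O)O1 | intermediate (not isolated)
18 | 3-{[2,4-dihydroxy-6-methoxy-3-[(2R)-2-methylbutanoyl]-5-(3-methylbut-2-en-1-yl)phenyl]methyl}-6-ethyl-4-hydroxy-5-methyl-2H-pyran-2-one | CCc1oc(=O)c(Cc2c(O)c(C(=O)[C@H](C)CC)c(O)c(CC=C(C)C)c2OC)c(O)c1C | target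

**Step count.** Total: 8 steps. Longest linear sequence: 5 steps (1 → 3 → 4 → 8 → 10 → 18).

**Steps most likely to fail**

Step 5 (key step). The lactone may reclose faster than the hindered, vinylogous-carbonate-like ester carbon is attacked, so that conversion stalls. Long heating with methoxide could also cleave the β-diketone by retro-Claisen or erode the α-stereocentre. The fallback builds the same arene by electrophilic substitution; it sets out from 5 and comes back at 10. Acid 5 is converted with SOCl2 into (2R)-2-methylbutanoyl chloride F1. F1 acylates phloroglucinol (AlCl3, PhNO2, rt) to give (2R)-2-methyl-1-(2,4,6-trihydroxyphenyl)butan-1-one F2. The non-chelated para hydroxyl of F2 is methylated selectively (Me2SO4, 1 equiv, K2CO3, acetone) to (2R)-1-(2,6-dihydroxy-4-methoxyphenyl)-2-methylbutan-1-one F3. C-Prenylation of F3 at one of its two equivalent ring positions (prenyl bromide, DBU, THF) should then give 10.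

Step 1. The allylation may be diverted by double C3-prenylation, by attack at the tertiary allyl terminus (reverse prenyl), or by loss of the π-allyl ligand as isoprene. The fallback replaces allylic substitution by cross-coupling; it sets out from 1 and comes back at 4, so that 3 and step 2 are bypassed. Pyranone 1 is O-methylated (Me2SO4, K2CO3, acetone) to 4-methoxy-6-methyl-2H-pyran-2-one F4. Electrophilic bromination at C3 (NBS, MeCN, rt) gives 3-bromo-4-methoxy-6-methyl-2H-pyran-2-one F5. Stille coupling of F5 with tributyl(3-methylbut-2-en-1-yl)stannane (Pd(PPh3)4, LiCl, DMF, 80 °C) should give 4.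

Step 8. The pyranone methide may be consumed by self-condensation to a methylene-bis-pyranone before the hindered, acyl-deactivated arene attacks it. The fallback reverses the polarity and places the electrophile on the arene; it sets out from 10 and comes back at 18. Arene 10 is aminomethylated at its only free ring carbon with Eschenmoser's salt (MeCN, rt) to (2R)-1-{3-[(dimethylamino)methyl]-2,6-dihydroxy-4-methoxy-5-(3-methylbut-2-en-1-yl)phenyl}-2-methylbutan-1-one F6. Heating F6 with 15 (dioxane, 100 °C) should expel dimethylamine to give an ortho-quinone methide, which C3 of 15 traps as 18.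

**Further compounds**
F1 | step 5 | (2R)-2-methylbutanoyl chloride | CC[C@@H](C)C(=O)Cl
F2 | step 5 | (2R)-2-methyl-1-(2,4,6-trihydroxyphenyl)butan-1-one | CC[C@@H](C)C(=O)c1c(O)cc(O)cc1O
F3 | step 5 | (2R)-1-(2,6-dihydroxy-4-methoxyphenyl)-2-methylbutan-1-one | CC[C@@H](C)C(=O)c1c(O)cc(OC)cc1O
F4 | step 1 | 4-methoxy-6-methyl-2H-pyran-2-one | COc1cc(C)oc(=O)c1
F5 | step 1 | 3-bromo-4-methoxy-6-methyl-2H-pyran-2-one | COc1cc(C)oc(=O)c1Br
F6 | step 8 | (2R)-1-{3-[(dimethylamino)methyl]-2,6-dihydroxy-4-methoxy-5-(3-methylbut-2-en-1-yl)phenyl}-2-methylbutan-1-one | CC[C@@H](C)C(=O)c1c(O)c(CN(C)C)c(OC)c(CC=C(C)C)c1O
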